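**Remark on the chemistry:** the target has no stereocentre, so flavanone 9 is made as a racemate (one enantiomer drawn); it is assumed that the Lewis acid in step 1 cleaves the more crowded of the two methoxy groups ortho to the new ketone.

## Analysis of the target

- Target 10 is a flavone (2-aryl-4H-chromen-4-one). Ring A carries methoxy groups at C5, C7 and C8, ring C a methoxy group at C3, and ring B is a 2-methoxyphenyl group on C2.
- There is no stereocentre. Ring B is only twisted out of the chromone plane by its ortho substituent and the C3 methoxy group.
- Ring A is pentasubstituted and electron-rich, with C6 as its one free, nucleophilic position. The C5 methoxy group lies peri to the C4 carbonyl and is the ether most easily cleaved by Lewis acids.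
- The difficulty is regiochemical. Five methyl ethers must be placed without ambiguity, the 5,7,8 pattern must not be confused with the 5,6,7 pattern, and C3 must carry oxygen, which chalcone and 1,3-diketone routes do not supply unless the ketone component already has it.
- The strategy rests on ring C in its 2,3-dihydro form. C2 is benzylic to ring B and bonded to O1, so a C2–H can leave as hydride to give a doubly stabilised cation. C3 lies α to the C4 carbonyl, already bears its methoxy group, and can react as an enol carbon.
- Joining C2 and C3 oxidatively lets ring B enter as the benzyl halide 5 and lets C3, C4 and the C3 oxygen enter together as the acid chloride 2.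

## Retrosynthetic reasoning

**10 to 9.** The C2=C3 double bond is removed first, giving the trans-flavanone 9. In 9 both carbons are sp3 and can be joined by a polar bond formation. The forward step is a dehydrogenation of a flavanone, which also erases both stereocentres of 9, so their configuration never has to be controlled.

**9 to 8.** The C2–C3 bond is cut. It is the one C–C bond of ring C that touches neither ring A nor the carbonyl carbon. Cutting it leaves an aryl benzyl ether and a two-carbon enol side chain on the same ring, as in enol acetate 8. A classical aldol cut at this bond would need ring B as an aldehyde and would close ring C later through O1–C2 under base, where chalcone, flavanone and aurone interconvert. Here both carbons stay at their lower oxidation level and are joined by removing hydride from the ether CH2 with a quinone oxidant. The forward reaction must generate the oxocarbenium ion at C2 and have the enol carbon capture it in a six-membered closure before anything else does.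

**8 to 6.** The enol ester C–O bond is cut, giving ketone 6 by way of its lithium enolate 7. An acetate is chosen because it is less easily oxidised than a silyl enol ether and loses its acyl group cleanly after the C–C bond has formed. The forward reaction has to acylate the enolate on oxygen.

**6 to 4 and 5.** The O1–CH2 bond is cut, which gives phenol 4 and benzyl chloride 5. This bond forms by plain O-alkylation and brings in ring B with C2 at the benzyl oxidation level that the key step needs.

**4 to 1 and 2.** The C4a–C4 bond is cut. Arene 1 has only one kind of free position, so acylation with 2 poses no regiochemical question in the C–C bond formation, and 2 delivers C4, C3 and the C3 methoxy group in one piece. The forward reaction passes through ketone 3 and must then free one ortho oxygen as the phenol that becomes O1.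

## Alternatives that were turned down

**Alternative 1:** aryne insertion into an acrylic acid.
- Disconnection: C8a–O1 and C4a–C4 at ring A, and O1–C2 in ring C, leading to 3,5,7-trimethoxy-2-(2-methoxyphenyl)-4H-chromen-4-one A1.
- Forward key step: 3,5-dimethoxybenzyne A2, generated with fluoride, would insert into the carboxyl C–O bond of 2,3-dimethoxy-3-(2-methoxyphenyl)prop-2-enoic acid A3. The resulting ortho-acylphenoxide would then displace the β-methoxide by addition–elimination.
- For it: three ring bonds form in one operation, the flavone oxidation level and the C3 methoxy group are reached directly, and the methoxy group next to the aryne steers the carboxylate oxygen to the remote aryne carbon, which is the orientation needed.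
- Against it: A1 has hydrogen at C8. Oxygenating C8 afterwards means distinguishing C8 from C6, both flanked by oxygen, and costs several steps. An aryne that already carried the third methoxy group would have an ether next to each aryne carbon and lose the regiocontrol. A2 and A3 each need their own multistep preparation.
- Comparison: this route is stronger on convergence and needs no dehydrogenation. The chosen route instead has all four ring A oxygens fixed in 1 from the first step and needs no late C–H oxygenation.

**Alternative 2:** carbonylative alkyne annulation.
- Disconnection: C4a–C4, C4–C3 and O1–C2, leading to 5,7,8-trimethoxy-2-(2-methoxyphenyl)-4H-chromen-4-one A4.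
- Forward key step: 2-iodo-3,5,6-trimethoxyphenol A5, 2-ethynylanisole A6 and carbon monoxide A7 would combine under PdCl2(PPh3)2 in diethylamine. The sequence is oxidative addition of the C–I bond to zerovalent palladium, CO insertion, coupling to an ynone and amine-assisted 6-endo closure by the phenol.
- For it: the reaction type is well established, catalytic and convergent, and ring A arrives complete. Its key step is clearly less risky than the one chosen here.
- Against it: A4 has hydrogen at C3, so the C3 oxygen must be added afterwards by metalation and oxidation followed by methylation. A5 needs an iodination ortho to the hydroxyl group in competition with the position between two methoxy groups. The 5-exo closure to an aurone competes.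
- Comparison: this route wins on precedent. The chosen route brings the C3 oxygen in with C3 itself and needs no functionalisation of the finished heterocycle, which keeps it at five steps.

**Alternative 3:** ring A by Moore rearrangement.
- Disconnection: C4a–C5 of ring A, which is built last on a pyranone, leading to 5,8-dihydroxy-3,7-dimethoxy-2-(2-methoxyphenyl)-4H-chromen-4-one A8.
- Forward key step: heating 4-hydroxy-3-methoxy-4-[5-methoxy-6-(2-methoxyphenyl)-4-oxo-4H-pyran-2-yl]cyclobut-2-en-1-one A9 would open the four-membered ring to a dienylketene. A 6π closure onto the pyranone carbon and tautomerisation would give A8.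
- For it: the ring A pattern is fixed by the cyclobutenone, no Lewis acid ether cleavage is involved, and the key step is neutral and thermal.
- Against it: A9 requires a metalated 2-aryl-3-methoxypyranone and a squaric acid derivative, each several steps away. Capture of the ketene by the neighbouring hydroxyl group to give a furanone competes with closure onto a non-aromatic carbon. A8 is an air-sensitive hydroquinone that needs two further methylations, one at the chelated C5 hydroxyl.
- Comparison: this route is stronger on regiochemical certainty in ring A. The chosen route is far shorter and avoids the hydroquinone oxidation level.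

Key step: step 4

## Route

**Step 1**
Reactants: 1 1,2,3,5-tetramethoxybenzene; 2 methoxyacetyl chloride
Product: 4 1-(2-hydroxy-3,4,6-trimethoxyphenyl)-2-methoxyethan-1-one, via tetramethoxyphenyl ketone 3 (not isolated)
Conditions: AlCl3 (2.5 equiv), Et2O, 0 °C to reflux; aq. HCl
Reagents that add atoms: none
Why: Friedel–Crafts acylation at the single kind of free position of 1 should give 3; the AlCl3 chelate between the ketone and an ortho ether should then cleave the ortho methoxy group that also has a methoxy neighbour and is twisted out of the ring plane, and the aluminium phenolate formed resists further cleavage.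

**Step 2**
Reactants: 4 1-(2-hydroxy-3,4,6-trimethoxyphenyl)-2-methoxyethan-1-one; 5 2-methoxybenzyl chloride
Product: 6 2-methoxy-1-{3,4,6-trimethoxy-2-[(2-methoxybenzyl)oxy]phenyl}ethan-1-one
Conditions: K2CO3, NaI (cat.), DMF, 60 °C
Reagents that add atoms: none
Why: Williamson ether synthesis; carbonate deprotonates only the phenol, not the ketone α-CH2, and the benzylic halide, activated by iodide exchange, is a good SN2 electrophile even for this flanked phenoxide.

**Step 3**
Reactants: 6 2-methoxy-1-{3,4,6-trimethoxy-2-[(2-methoxybenzyl)oxy]phenyl}ethan-1-one
Product: 8 (Z)-2-methoxy-1-{3,4,6-trimethoxy-2-[(2-methoxybenzyl)oxy]phenyl}ethenyl acetate, via lithium enolate 7 (not isolated)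
Conditions: LiN(SiMe3)2, THF, −78 °C; Ac2O, −78 to 0 °C
Reagents that add atoms: acetic anhydride, CC(=O)OC(C)=O
Why: Kinetic enolate formation followed by O-acylation with a hard anhydride; lithium chelation between the enolate oxygen and the α-methoxy oxygen should place these cis, giving the Z enol acetate, and the base-only conditions spare the acid-sensitive ortho-methoxybenzyl ether.

**Step 4**
Reactants: 8 (Z)-2-methoxy-1-{3,4,6-trimethoxy-2-[(2-methoxybenzyl)oxy]phenyl}ethenyl acetate
Product: 9 rac-(2S,3S)-3,5,7,8-tetramethoxy-2-(2-methoxyphenyl)chroman-4-one (trans)
Conditions: DDQ (1.3 equiv), 2,6-dichloropyridine, LiClO4, 4 Å molecular sieves, ClCH2CH2Cl, 0 °C to rt; aq. NaHCO3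
Reagents that add atoms: none
Why: Proposed new method: DDQ should form a charge-transfer complex with the electron-rich ether, take an electron and then remove hydrogen from the OCH2 group, the only C–H bond that is both α to the ring A ether oxygen and benzylic to ring B, so the same oxocarbenium ion ArO+=CH–Ar′ results whichever ring is oxidised first. The enol acetate carbon bearing the methoxy group then attacks this carbon to form C2–C3, and the acetyl group of the resulting acyloxocarbenium ion passes to the reduced quinone and ends as acetic acid after work-up. The closest known reaction type is DDQ-mediated oxidative C–H cleavage of benzylic and allylic alkyl ethers with capture of the oxocarbenium ion by a tethered enol acetate to give tetrahydropyranones; new here are the aryl-bound ether oxygen and a nucleophile carried on that same aryl ring. Ring C closes in a 6-endo-trig mode, with both the enol C=C bond and the O+=C bond inside the new ring, which is feasible because the enol acetate is twisted out of the plane of the 2,6-disubstituted ring A and offers its π face to the cation. C2 and C3 are set together: a chair-like closure of the (E)-oxocarbenium ion places the aryl group equatorial, and C3, being α to the ketone, can equilibrate to the trans isomer with both substituents equatorial; the product is racemic and both centres disappear in step 5. The step needs DDQ to cleave this C–H bond in preference to degrading ring A or adding to the enol double bond; the ortho-methoxy group of ring B stabilises the cation, the acetate makes the enol less oxidisable than a silyl enol ether, and 2,6-dichloropyridine, LiClO4 and sieves suppress acid- and water-induced loss of the enol acetate and of the benzyl group. Further oxidation of 9 would only lead on to 10.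

**Step 5**
Reactants: 9 rac-(2S,3S)-3,5,7,8-tetramethoxy-2-(2-methoxyphenyl)chroman-4-one
Product: 10 3,5,7,8-tetramethoxy-2-(2-methoxyphenyl)-4H-chromen-4-one
Conditions: I2 (10 mol %), dry DMSO, 120 °C; aq. Na2S2O3
Reagents that add atoms: none
Why: Iodine-catalysed dehydrogenation of a flavanone: the electron-rich C3 enol is iodinated, HI is lost across C2–C3 and DMSO reoxidises the HI; both stereocentres of 9 vanish.

## Compound list

1 | 1,2,3,5-tetramethoxybenzene | COc1cc(OC)c(OC)c(OC)c1 | starting material
2 | methoxyacetyl chloride | COCC(Cl)=O | starting material
3 | 2-methoxy-1-(2,3,4,6-tetramethoxyphenyl)ethan-1-one | COCC(=O)c1c(OC)cc(OC)c(OC)c1OC | intermediate (not isolated)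
4 | 1-(2-hydroxy-3,4,6-trimethoxyphenyl)-2-methoxyethan-1-one | COCC(=O)c1c(OC)cc(OC)c(OC)c1O | intermediate
5 | 2-methoxybenzyl chloride | COc1ccccc1CCl | starting material
6 | 2-methoxy-1-{3,4,6-trimethoxy-2-[(2-methoxybenzyl)oxy]phenyl}ethan-1-one | COCC(=O)c1c(OC)cc(OC)c(OC)c1OCc1ccccc1OC | intermediate
7 | lithium (Z)-2-methoxy-1-{3,4,6-trimethoxy-2-[(2-methoxybenzyl)oxy]phenyl}ethen-1-olate | CO/C=C(\O[Li])c1c(OC)cc(OC)c(OC)c1OCc1ccccc1OC | intermediate (not isolated)
8 | (Z)-2-methoxy-1-{3,4,6-trimethoxy-2-[(2-methoxybenzyl)oxy]phenyl}ethenyl acetate | CO/C=C(\OC(C)=O)c1c(OC)cc(OC)c(OC)c1OCc1ccccc1OC | intermediate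
9 | rac-(2S,3S)-3,5,7,8-tetramethoxy-2-(2-methoxyphenyl)chroman-4-one (trans; racemic, 2S,3S enantiomer drawn) | CO[C@H]1[C@H](c2ccccc2OC)Oc2c(OC)c(OC)cc(OC)c2C1=O | intermediate
10 | 3,5,7,8-tetramethoxy-2-(2-methoxyphenyl)-4H-chromen-4-one | COc1ccccc1-c1oc2c(OC)c(OC)cc(OC)c2c(=O)c1OC | target

## Step count and least certain steps

Total step count: 5. Longest linear sequence: 5 steps (1 to 4 to 6 to 8 to 9 to 10).

**Step 4 (key step).**
- What may go wrong: electron transfer from ring A may be followed by degradation of that ring instead of C–H cleavage. DDQ may add to the enol double bond. Traces of water may capture the oxocarbenium ion, which amounts to oxidative loss of the benzyl group. All of these gain ground if the 6-endo closure is slow, because an aryl-bound oxygen stabilises the cation less than an alkyl ether oxygen and the enol carbon must reach past a crowded ring.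
- Fallback by known chemistry, from 4 to 10: phenol 4 would be acylated with 2-methoxybenzoyl chloride in pyridine to give 3,5,6-trimethoxy-2-(2-methoxyacetyl)phenyl 2-methoxybenzoate F1. KOH in pyridine at 50 °C, then acetic acid, would move the aroyl group to carbon (Baker–Venkataraman rearrangement) and give 1-(2-hydroxy-3,4,6-trimethoxyphenyl)-2-methoxy-3-(2-methoxyphenyl)propane-1,3-dione F2. Cyclodehydration with catalytic H2SO4 in acetic acid at 90 °C would close O1–C2 and give 10 directly.

**Step 1.**
- What may go wrong: the acylium–AlCl3 complex may lose CO to a methoxymethyl cation, so that the ring is alkylated instead of acylated. A second ether, or the less crowded ortho methoxy group, may be cleaved on heating.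
- Fallback, from 1 to 4: lithiation of 1 with n-BuLi and TMEDA in THF at 0 °C, between two methoxy groups, would give (2,3,4,6-tetramethoxyphenyl)lithium F3. Addition to N,2-dimethoxy-N-methylacetamide would give ketone 3, here isolated, with no acylium ion involved. A single chelation-directed demethylation with BCl3 in CH2Cl2 at −78 to 0 °C would then give 4.

**Step 3.**
- What may go wrong: the enolate may be acylated on carbon instead of oxygen, and the enol geometry may be mixed.
- Fallback, from 6 to 8: acid-catalysed enol ester exchange with isopropenyl acetate and catalytic p-toluenesulfonic acid at reflux, in which acetone distils off. No enolate is involved, so C-acylation cannot occur, and either enol isomer should serve in step 4. No new compound arises on the way (F0).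

**Step 5.**
- What may go wrong: the 3-iodo-3-methoxy intermediate may be hydrolysed, with loss of the C3 methyl ether, or C6 of ring A may be iodinated.
- Fallback, from 9 to 10: halogen-free dehydrogenation with DDQ in dioxane at reflux with catalytic p-toluenesulfonic acid. This removes hydride from C2 of the enol form and a proton from C3. No new compound arises on the way (F0).

## Further compounds

F1 | step 4 | 3,5,6-trimethoxy-2-(2-methoxyacetyl)phenyl 2-methoxybenzoate | COCC(=O)c1c(OC)cc(OC)c(OC)c1OC(=O)c1ccccc1OC
F2 | step 4 | 1-(2-hydroxy-3,4,6-trimethoxyphenyl)-2-methoxy-3-(2-methoxyphenyl)propane-1,3-dione (racemic) | COC(C(=O)c1ccccc1OC)C(=O)c1c(OC)cc(OC)c(OC)c1O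
F3 | step 1 | (2,3,4,6-tetramethoxyphenyl)lithium | [Li]c1c(OC)cc(OC)c(OC)c1OC
F0 | step 3 | none | none
F0 | step 5 | none | none
A1 | alternative 1 | 3,5,7-trimethoxy-2-(2-methoxyphenyl)-4H-chromen-4-one | COc1ccccc1-c1oc2cc(OC)cc(OC)c2c(=O)c1OC
A2 | alternative 1 | 3,5-dimethoxybenzyne | COC1=CC(OC)=CC#C1
A3 | alternative 1 | 2,3-dimethoxy-3-(2-methoxyphenyl)prop-2-enoic acid | COC(C(=O)O)=C(OC)c1ccccc1OC
A4 | alternative 2 | 5,7,8-trimethoxy-2-(2-methoxyphenyl)-4H-chromen-4-one | COc1ccccc1-c1cc(=O)c2c(OC)cc(OC)c(OC)c2o1
A5 | alternative 2 | 2-iodo-3,5,6-trimethoxyphenol | COc1cc(OC)c(I)c(O)c1OC
A6 | alternative 2 | 2-ethynylanisole | COc1ccccc1C#C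
A7 | alternative 2 | carbon monoxide | [C-]#[O+]
A8 | alternative 3 | 5,8-dihydroxy-3,7-dimethoxy-2-(2-methoxyphenyl)-4H-chromen-4-one | COc1ccccc1-c1oc2c(O)c(OC)cc(O)c2c(=O)c1OC
A9 | alternative 3 | 4-hydroxy-3-methoxy-4-[5-methoxy-6-(2-methoxyphenyl)-4-oxo-4H-pyran-2-yl]cyclobut-2-en-1-one (racemic) | COC1=CC(=O)C1(O)c1cc(=O)c(OC)c(-c2ccccc2OC)o1
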